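The target is fisetinidol-(4β→8)-catechin-(6→4α)-fisetinidol. The retrosynthesis cuts C4(unit 1)–C8(catechin) first and C4(unit 2)–C6(catechin) second, leaving one catechin nucleophile and two copies of one C4-oxygenated fisetinidol electrophile.
Forward: (+)-taxifolin loses its 5-OH and its C4 carbonyl becomes a C4 leaving group (6). (+)-Catechin is benzylated and capped with bromine at C8 (10). C4–C6 is joined first (step 9) and the cap removed; a second copy of 6 is tied to the dimer by a glutarate bridge between the two 3-hydroxyls, C4–C8 is closed (step 13), and the bridge and eleven benzyl groups come off.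
Enabling feature: in unit 1, O7 (para to C4a) and O1 (on C8a, ortho to C4a) of ring A make C4 a planar benzylic cation, so either C4 epimer of the leaving group converges on one intermediate. C8, between O1 and O7, is the last free carbon of the phloroglucinol ring D. The carbinol carbons C3 lie one bond from C4 (unit 1) and four bonds from C8 (catechin), so they can carry a short tether.
Stereochemistry: C2 and C3 of both fisetinidol units come from (+)-taxifolin, those of the middle unit from (+)-catechin. C4 of unit 2 (4α, 3,4-trans) arises by attack anti to the 3-benzyloxy group. C4 of unit 1 (4β, 3,4-cis, the contra-steric centre) is set by tether-enforced delivery syn to the C3 oxygen.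

Key step: step 13

Assumption: commercial (+)-taxifolin and (+)-catechin are taken as the single (2R,3R) and (2R,3S) enantiomers. Compounds 6, 7, 15 and 16 are carried as mixtures of C4 epimers, so C4 has no descriptor in their SMILES; both epimers give the same cation.

Step 1
Reactants: 1 (+)-taxifolin, (2R,3R)-3,5,7,3',4'-pentahydroxyflavanone
Product: 2 (2R,3R)-7,3',4'-tri-O-benzyltaxifolin (3-OH and 5-OH free)
Conditions: BnBr (3.1 equiv), K2CO3, DMF, Ar, rt
Reagents that add atoms: benzyl bromide, BrCc1ccccc1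
Why: Williamson etherification should take only the three acidic phenols at C7, C3' and C4', because the 5-OH is tied up in a hydrogen bond to the C4 carbonyl and the 3-OH is a much less acidic alcohol, while the mild base at room temperature under argon should leave C2 and C3 untouched.

Step 2
Reactants: 2 (2R,3R)-7,3',4'-tri-O-benzyltaxifolin
Product: 3 (2R,3R)-7,3',4'-tri-O-benzyltaxifolin 5-O-triflate
Conditions: PhNTf2, i-Pr2NEt, DMAP (cat.), CH2Cl2, 0 °C to rt
Reagents that add atoms: N-phenylbis(trifluoromethanesulfonimide), O=S(=O)(N(c1ccccc1)S(=O)(=O)C(F)(F)F)C(F)(F)F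
Why: Phenol-selective O-sulfonylation, in which the mild triflyl donor reacts through the phenoxide of the only remaining phenol and should leave the secondary 3-OH alone, marks C5–O as the one bond to be excised.

Step 3
Reactants: 3 (2R,3R)-7,3',4'-tri-O-benzyltaxifolin 5-O-triflate
Product: 4 (2R,3R)-7,3',4'-tri-O-benzylfustin
Conditions: Pd(OAc)2 (cat.), dppf, HCO2H, Et3N, DMF, 60 °C
Reagents that add atoms: none
Why: Palladium-catalysed formate reduction of an aryl triflate, in which zerovalent palladium formed in the flask inserts into the C5–O bond activated by the ortho carbonyl, formate delivers hydride with loss of CO2 and reductive elimination gives the 5-deoxy ring A, should spare the benzyl ethers (homogeneous catalyst), and the formate buffer should be too weakly basic to open the pyranone ring.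

Step 4
Reactants: 4 (2R,3R)-7,3',4'-tri-O-benzylfustin
Product: 5 (2R,3S,4R)-7,3',4'-tris(benzyloxy)flavan-3,4-diol (2,3-trans-3,4-trans)
Conditions: NaBH4, THF/MeOH, 0 °C
Reagents that add atoms: none
Why: Borohydride reduction of a 2,3-trans-dihydroflavonol should give mainly the 2,3-trans-3,4-trans diol by hydride delivery to the β face of the carbonyl, and any 4-epimer is harmless because C4 is ionised later.

Step 5
Reactants: 5 (2R,3S,4R)-7,3',4'-tris(benzyloxy)flavan-3,4-diol
Product: 6 (2R,3S)-7,3',4'-tris(benzyloxy)-4-(2-ethoxyethoxy)flavan-3-ol (both C4 epimers)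
Conditions: CSA (cat.), 2-ethoxyethanol/CH2Cl2, 4 Å MS, rt
Reagents that add atoms: 2-ethoxyethanol, CCOCCO
Why: In this acid-catalysed SN1 solvolysis only the C4 hydroxyl is benzylic to the O7/O1-activated ring A and ionises, the large excess of alcohol traps the cation before ring A of another molecule can, and the 3-OH stays free as the later anchor.

Step 6
Reactants: 6 (2R,3S)-7,3',4'-tris(benzyloxy)-4-(2-ethoxyethoxy)flavan-3-ol
Product: 7 (2R,3S)-3,7,3',4'-tetrakis(benzyloxy)-4-(2-ethoxyethoxy)flavan (both C4 epimers)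
Conditions: NaH, BnBr, DMF, 0 °C to rt
Reagents that add atoms: benzyl bromide, BrCc1ccccc1
Why: Williamson benzylation of the only free hydroxyl, under conditions to which the C4 ether is inert, installs a bulky non-participating 3-O group that tolerates butyllithium and falls off in the final hydrogenolysis.

Step 7
Reactants: 8 (+)-catechin, (2R,3S)-3,5,7,3',4'-pentahydroxyflavan
Product: 9 5,7,3',4'-tetra-O-benzyl-(+)-catechin
Conditions: BnBr (4.2 equiv), K2CO3, DMF, 0 °C to rt
Reagents that add atoms: benzyl bromide, BrCc1ccccc1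
Why: Williamson etherification of the four phenols leaves the far less acidic 3-OH free.

Step 8
Reactants: 9 5,7,3',4'-tetra-O-benzyl-(+)-catechin
Product: 10 8-bromo-5,7,3',4'-tetra-O-benzyl-(+)-catechin
Conditions: NBS (1.0 equiv), CH2Cl2, −78 °C to rt
Reagents that add atoms: N-bromosuccinimide, O=C1CCC(=O)N1Br
Why: Electrophilic aromatic bromination of the phloroglucinol ring D should occur at C8, which is less hindered than C6 between two benzyloxy groups, and so caps the normally preferred nucleophilic site.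

Step 9
Reactants: 7 (2R,3S)-3,7,3',4'-tetrakis(benzyloxy)-4-(2-ethoxyethoxy)flavan; 10 8-bromo-5,7,3',4'-tetra-O-benzyl-(+)-catechin
Product: 12 3,7,3',4'-tetra-O-benzylfisetinidol-(4α→6)-8-bromo-5,7,3',4'-tetra-O-benzylcatechin, via flavan-4-yl cation 11 (not isolated)
Conditions: TMSOTf (0.2 equiv), 10 (3 equiv, excess recovered), CH2Cl2, 4 Å MS, −78 to −30 °C
Reagents that add atoms: none
Why: In this Lewis-acid-catalysed Friedel–Crafts alkylation of a halogen-capped flavan-3-ol by a flavan-4-yl cation both epimers of 7 give cation 11, C6 is the only free carbon of ring D, and the bulky arene should enter pseudo-axially on the α face anti to the 3-benzyloxy group, setting C4 of unit 2 as 4α (4S, 3,4-trans).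

Step 10
Reactants: 12 3,7,3',4'-tetra-O-benzylfisetinidol-(4α→6)-8-bromo-5,7,3',4'-tetra-O-benzylcatechin
Product: 14 3,7,3',4'-tetra-O-benzylfisetinidol-(4α→6)-5,7,3',4'-tetra-O-benzylcatechin (C8–H; catechin 3-OH free), via 8-lithio lithium alkoxide 13 (not isolated)
Conditions: n-BuLi (2.5 equiv), THF, −78 °C; then H2O
Reagents that add atoms: none
Why: Bromine–lithium exchange after deprotonation of the 3-OH is faster at −78 °C than benzylic metalation, and protonation of 13 frees C8 without touching any stereocentre.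

Step 11
Reactants: 6 (2R,3S)-7,3',4'-tris(benzyloxy)-4-(2-ethoxyethoxy)flavan-3-ol
Product: 15 3-O-(4-carboxybutanoyl) derivative of 6 (hemiglutarate; both C4 epimers)
Conditions: glutaric anhydride, DMAP, Et3N, CH2Cl2, rt
Reagents that add atoms: glutaric anhydride, O=C1CCCC(=O)O1
Why: DMAP-catalysed ring opening of the cyclic anhydride by the secondary 3-OH gives the half ester under basic conditions that leave the acid-labile C4 ether intact.

Step 12
Reactants: 14 3,7,3',4'-tetra-O-benzylfisetinidol-(4α→6)-5,7,3',4'-tetra-O-benzylcatechin; 15 hemiglutarate of 6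
Product: 16 mixed glutarate diester joining O3 of the catechin unit of 14 to O3 of the C4-(2-ethoxyethoxy) fisetinidol unit (both C4 epimers)
Conditions: DCC, DMAP (cat.), CH2Cl2, 0 °C to rt
Reagents that add atoms: none
Why: Steglich esterification joins the acid to the only free hydroxyl of 14 under neutral conditions with retention at both C3 centres.

Step 13
Reactants: 16 glutarate-tethered dimer/electrophile pair
Product: 18 3,3-O-glutaryl-bridged undeca-O-benzyl fisetinidol-(4β→8)-catechin-(6→4α)-fisetinidol (14-membered bis-lactone), via tethered flavan-4-yl cation 17 (not isolated)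
Conditions: TMSOTf (0.3 equiv), CH2Cl2 (1 mM), 4 Å MS, −78 to −20 °C; then aq. NaHCO3
Reagents that add atoms: none
Why: TMSOTf activates the chelating 2-ethoxyethoxy group and both C4 epimers of 16 ionise to the same planar cation 17, stabilised by O7 (para to C4a) and O1 (on C8a) of ring A as a p-quinone-methide-type oxocarbenium ion, after which C8 of ring D attacks in a Friedel–Crafts alkylation and H8 is lost. The closest known reaction type is the Lewis-acid-catalysed intramolecular C4–C8 condensation of two benzylated flavan-3-ol units joined through their 3-hydroxyls by a dicarboxylate linker, which leads to 3,4-cis interflavan bonds in the 2,3-trans series. The only ring closed is the temporary 14-membered bis-lactone (C4, C3, O, the five glutaryl carbons, O, C3, C2, O1, C8a, C8), a 14-exo-trig closure with respect to the C4=C4a bond of the quinone-methide form. The one new stereocentre, C4 of unit 1, is controlled by C3 through the tether: attack on the half-chair cation must be pseudo-axial, the α path places the incoming ring D anti (about 180°) to the C3–O bond, which the short chain cannot span, whereas the β path on the conformer with equatorial C2-aryl and C3-ester groups keeps them gauche, so the aryl group should end up 4β (4R, 3,4-cis). Site selectivity is secured because C6 of ring D is already substituted, C8 is the only doubly oxygen-flanked carbon the tether can reach and the resorcinol-type rings of the fisetinidol units are much weaker nucleophiles, while high dilution suppresses intermolecular alkylation. Participation of the C3 ester carbonyl should give a dioxolenium ion only reversibly and so should not divert the reaction.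

Step 14
Reactants: 18 glutaryl-bridged undeca-O-benzyl trimer
Product: 19 undeca-O-benzyl fisetinidol-(4β→8)-catechin-(6→4α)-fisetinidol (3-OH of unit 1 and of catechin free; 3-OBn on unit 2)
Conditions: NaOMe (cat.), MeOH/THF, rt to 40 °C
Reagents that add atoms: none
Why: Zemplén-type transesterification cleaves both ester bonds at the acyl carbons, so both C3–O bonds and all stereocentres are retained and the benzyl ethers are inert.

Step 15
Reactants: 19 undeca-O-benzyl trimer diol
Product: 20 fisetinidol-(4β→8)-catechin-(6→4α)-fisetinidol (CNP0289228.2)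
Conditions: H2 (1 atm), Pd(OH)2/C, THF/MeOH/H2O, rt
Reagents that add atoms: none
Why: Hydrogenolysis of the eleven benzyl ethers over Pd(OH)2/C under one atmosphere of hydrogen is the standard end game for benzylated oligoflavanoids and should spare the C2–O1 bonds and the robust 5-deoxy interflavan C4–aryl bonds.

Compound list
1 | (+)-taxifolin, (2R,3R) | Oc1cc(O)c2c(c1)O[C@H](c1ccc(O)c(O)c1)[C@@H](O)C2=O | starting material
2 | (2R,3R)-7,3',4'-tri-O-benzyltaxifolin | c4ccccc4COc1cc(O)c2c(c1)O[C@H](c1ccc(OCc4ccccc4)c(OCc4ccccc4)c1)[C@@H](O)C2=O | intermediate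
3 | (2R,3R)-7,3',4'-tri-O-benzyltaxifolin 5-O-triflate | c4ccccc4COc1cc(OS(=O)(=O)C(F)(F)F)c2c(c1)O[C@H](c1ccc(OCc4ccccc4)c(OCc4ccccc4)c1)[C@@H](O)C2=O | intermediate
4 | (2R,3R)-7,3',4'-tri-O-benzylfustin | c4ccccc4COc1ccc2c(c1)O[C@H](c1ccc(OCc4ccccc4)c(OCc4ccccc4)c1)[C@@H](O)C2=O | intermediate
5 | (2R,3S,4R)-7,3',4'-tris(benzyloxy)flavan-3,4-diol | c4ccccc4COc1ccc2c(c1)O[C@H](c1ccc(OCc4ccccc4)c(OCc4ccccc4)c1)[C@@H](O)[C@@H]2O | intermediate
6 | (2R,3S)-7,3',4'-tris(benzyloxy)-4-(2-ethoxyethoxy)flavan-3-ol, C4 epimers | c4ccccc4COc1ccc2c(c1)O[C@H](c1ccc(OCc4ccccc4)c(OCc4ccccc4)c1)[C@@H](O)C2OCCOCC | intermediate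
7 | (2R,3S)-3,7,3',4'-tetrakis(benzyloxy)-4-(2-ethoxyethoxy)flavan, C4 epimers | c4ccccc4COc1ccc2c(c1)O[C@H](c1ccc(OCc4ccccc4)c(OCc4ccccc4)c1)[C@@H](OCc4ccccc4)C2OCCOCC | intermediate
8 | (+)-catechin, (2R,3S) | Oc1cc(O)c2c(c1)O[C@H](c1ccc(O)c(O)c1)[C@@H](O)C2 | starting material
9 | 5,7,3',4'-tetra-O-benzyl-(+)-catechin | c4ccccc4COc1cc(OCc4ccccc4)c2c(c1)O[C@H](c1ccc(OCc4ccccc4)c(OCc4ccccc4)c1)[C@@H](O)C2 | intermediate
10 | 8-bromo-5,7,3',4'-tetra-O-benzyl-(+)-catechin | Brc1c(OCc4ccccc4)cc(OCc4ccccc4)c2c1O[C@H](c1ccc(OCc4ccccc4)c(OCc4ccccc4)c1)[C@@H](O)C2 | intermediate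
11 | 3,7,3',4'-tetra-O-benzylfisetinidol C4 cation (not isolated) | c4ccccc4COc1ccc2c(c1)O[C@H](c1ccc(OCc4ccccc4)c(OCc4ccccc4)c1)[C@@H](OCc4ccccc4)[CH+]2 | intermediate
12 | tetra-O-benzylfisetinidol-(4α→6)-8-bromo-tetra-O-benzylcatechin | Brc1c(OCc4ccccc4)c([C@@H]2c3ccc(OCc4ccccc4)cc3O[C@H](c3ccc(OCc4ccccc4)c(OCc4ccccc4)c3)[C@H]2OCc4ccccc4)c(OCc4ccccc4)c2c1O[C@H](c1ccc(OCc4ccccc4)c(OCc4ccccc4)c1)[C@@H](O)C2 | intermediate
13 | 8-lithio lithium 3-alkoxide derived from 12 (not isolated) | [Li]c1c(OCc4ccccc4)c([C@@H]2c3ccc(OCc4ccccc4)cc3O[C@H](c3ccc(OCc4ccccc4)c(OCc4ccccc4)c3)[C@H]2OCc4ccccc4)c(OCc4ccccc4)c2c1O[C@H](c1ccc(OCc4ccccc4)c(OCc4ccccc4)c1)[C@@H](O[Li])C2 | intermediate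
14 | tetra-O-benzylfisetinidol-(4α→6)-tetra-O-benzylcatechin | c1c(OCc4ccccc4)c([C@@H]2c3ccc(OCc4ccccc4)cc3O[C@H](c3ccc(OCc4ccccc4)c(OCc4ccccc4)c3)[C@H]2OCc4ccccc4)c(OCc4ccccc4)c2c1O[C@H](c1ccc(OCc4ccccc4)c(OCc4ccccc4)c1)[C@@H](O)C2 | intermediate
15 | hemiglutarate of 6, C4 epimers | c4ccccc4COc1ccc2c(c1)O[C@H](c1ccc(OCc4ccccc4)c(OCc4ccccc4)c1)[C@@H](OC(=O)CCCC(=O)O)C2OCCOCC | intermediate
16 | glutarate-tethered precursor, C4 epimers | c1c(OCc4ccccc4)c([C@@H]2c3ccc(OCc4ccccc4)cc3O[C@H](c3ccc(OCc4ccccc4)c(OCc4ccccc4)c3)[C@H]2OCc4ccccc4)c(OCc4ccccc4)c2c1O[C@H](c1ccc(OCc4ccccc4)c(OCc4ccccc4)c1)[C@@H](OC(=O)CCCC(=O)O[C@H]6C(OCCOCC)c7ccc(OCc4ccccc4)cc7O[C@@H]6c7ccc(OCc4ccccc4)c(OCc4ccccc4)c7)C2 | intermediate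
17 | tethered flavan-4-yl cation (not isolated) | c1c(OCc4ccccc4)c([C@@H]2c3ccc(OCc4ccccc4)cc3O[C@H](c3ccc(OCc4ccccc4)c(OCc4ccccc4)c3)[C@H]2OCc4ccccc4)c(OCc4ccccc4)c2c1O[C@H](c1ccc(OCc4ccccc4)c(OCc4ccccc4)c1)[C@@H](OC(=O)CCCC(=O)O[C@H]6[CH+]c7ccc(OCc4ccccc4)cc7O[C@@H]6c7ccc(OCc4ccccc4)c(OCc4ccccc4)c7)C2 | intermediate
18 | glutaryl-bridged undeca-O-benzyl trimer, (4β→8) and (4α→6) | c4ccccc4COc1ccc2c(c1)O[C@H](c1ccc(OCc4ccccc4)c(OCc4ccccc4)c1)[C@@H](O5)[C@H]2c1c(OCc4ccccc4)c([C@@H]2c3ccc(OCc4ccccc4)cc3O[C@H](c3ccc(OCc4ccccc4)c(OCc4ccccc4)c3)[C@H]2OCc4ccccc4)c(OCc4ccccc4)c2c1O[C@H](c1ccc(OCc4ccccc4)c(OCc4ccccc4)c1)[C@@H](OC(=O)CCCC5=O)C2 | intermediate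
19 | undeca-O-benzyl trimer diol | c4ccccc4COc1ccc2c(c1)O[C@H](c1ccc(OCc4ccccc4)c(OCc4ccccc4)c1)[C@@H](O)[C@H]2c1c(OCc4ccccc4)c([C@@H]2c3ccc(OCc4ccccc4)cc3O[C@H](c3ccc(OCc4ccccc4)c(OCc4ccccc4)c3)[C@H]2OCc4ccccc4)c(OCc4ccccc4)c2c1O[C@H](c1ccc(OCc4ccccc4)c(OCc4ccccc4)c1)[C@@H](O)C2 | intermediate
20 | fisetinidol-(4β→8)-catechin-(6→4α)-fisetinidol | Oc1ccc2c(c1)O[C@H](c1ccc(O)c(O)c1)[C@@H](O)[C@H]2c1c(O)c([C@@H]2c3ccc(O)cc3O[C@H](c3ccc(O)c(O)c3)[C@H]2O)c(O)c2c1O[C@H](c1ccc(O)c(O)c1)[C@@H](O)C2 | target

Total step count: 15. Longest linear sequence: 12 (steps 1, 2, 3, 4, 5, 6, 9, 10, 12, 13, 14, 15).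

Steps most likely to fail

Step 13. The macrocyclisation may stall, intermolecular alkylation may take over, or the chain may prove loose enough to allow α attack and erode facial control.

Step 9. Attack by the hindered, bromine-deactivated C6 may be so slow that the cation alkylates ring A of another electrophile molecule, or the free 3-OH, instead.
The fallback sets out from 9 and 15 and comes back at 18. It reverses the order of the two interflavan bonds, so no halogen cap is needed.
- 9 is esterified with 15 (DCC, DMAP) to the glutarate-tethered monomer pair F1.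
- TMSOTf at high dilution closes C4–C8 to the glutaryl-bridged fisetinidol-(4β→8)-catechin F2.
- In F2, C6 is the only free carbon of ring D, now alkyl-activated rather than bromine-deactivated. It is alkylated with 7 (TMSOTf, CH2Cl2, low temperature) anti to the 3-benzyloxy group to give 18.
- Steps 8, 10 and 12 are then not needed.

Step 3. Warm amine-containing medium may open the pyranone ring of the triflate-activated dihydroflavonol by elimination of the ring-A phenoxide, and reclosure would erode the configuration at C2 and C3.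
The fallback sets out from 3 and comes back at 5. It removes the enolisable carbonyl before the C5–O bond is cut.
- 3 is first reduced (NaBH4, THF/MeOH, 0 °C; aryl triflates survive) to the 5-triflyloxy flavan-3,4-diol F3.
- F3 has no acidic C3–H and is deactivated towards self-condensation. Only then is the triflate removed by the same palladium/formate reduction, giving 5.

Further compounds
F1 | step 9 | glutarate-tethered pair of 9 and 6, C4 epimers | c1c(OCc4ccccc4)cc(OCc4ccccc4)c2c1O[C@H](c1ccc(OCc4ccccc4)c(OCc4ccccc4)c1)[C@@H](OC(=O)CCCC(=O)O[C@H]6C(OCCOCC)c7ccc(OCc4ccccc4)cc7O[C@@H]6c7ccc(OCc4ccccc4)c(OCc4ccccc4)c7)C2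
F2 | step 9 | glutaryl-bridged hepta-O-benzyl fisetinidol-(4β→8)-catechin | c4ccccc4COc1ccc2c(c1)O[C@H](c1ccc(OCc4ccccc4)c(OCc4ccccc4)c1)[C@@H](O5)[C@H]2c1c(OCc4ccccc4)cc(OCc4ccccc4)c2c1O[C@H](c1ccc(OCc4ccccc4)c(OCc4ccccc4)c1)[C@@H](OC(=O)CCCC5=O)C2
F3 | step 3 | (2R,3S,4R)-7,3',4'-tris(benzyloxy)-5-(triflyloxy)flavan-3,4-diol | c4ccccc4COc1cc(OS(=O)(=O)C(F)(F)F)c2c(c1)O[C@H](c1ccc(OCc4ccccc4)c(OCc4ccccc4)c1)[C@@H](O)[C@@H]2O
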